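**Retrosynthetic overview**

- C7–aryl bond, with the C7 acetate already in place: nickel-catalysed stereoconvergent radical cross-coupling of an α-acetoxyalkyl radical (from (S)-2-aryloxypropanal and acetyl bromide) with 4-iodoveratrole. This last step sets C7 and gives the target directly.
- C8–O(aryl) bond: Mitsunobu inversion of methyl (R)-lactate with 4-allyl-2,6-dimethoxyphenol sets C8 as S; the ester is then reduced to the aldehyde.
- Ring B phenol: resorcinol → dimethyl ether → C2 lithiation/borylation/oxidation → O-allylation → para-Claisen rearrangement.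
- Ring A iodide: catechol → veratrole → para-iodination.
- No ring is formed in the route; both benzene rings come from the starting materials, ring B being elaborated first and ring A attached last.

Assumption: the sense of induction of the chiral nickel catalyst at C7 is not known for this substrate; the ligand antipode written in step 9 is taken as the one matched with the 8S centre for the 7S product, and its mirror image is used if a test run shows the opposite.

**Route**

Step 1
Reactants: 1 resorcinol
Product: 2 1,3-dimethoxybenzene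
Conditions: MeI (2.5 equiv), K2CO3, acetone, reflux
Reagents that add atoms: methyl iodide, CI
Why: Williamson ether synthesis; both phenoxides are methylated by SN2 on MeI and no stereocenter is involved.

Step 2
Reactants: 2 1,3-dimethoxybenzene
Product: 5 2,6-dimethoxyphenol, via 2,6-dimethoxyphenyllithium 3 (not isolated), via dimethyl (2,6-dimethoxyphenyl)boronate 4 (not isolated)
Conditions: n-BuLi, THF, 0 °C to rt; B(OMe)3, −78 °C to rt; AcOH, 30% aq H2O2, 0 °C to rt
Reagents that add atoms: hydrogen peroxide, OO
Why: Directed ortho-metalation occurs only at C2 between the two cooperating methoxy groups, and borylation followed by peroxide oxidation (aryl shift from boron to oxygen) places the hydroxyl there.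

Step 3
Reactants: 5 2,6-dimethoxyphenol; 6 allyl bromide
Product: 7 2-(allyloxy)-1,3-dimethoxybenzene
Conditions: K2CO3, acetone, reflux
Reagents that add atoms: none
Why: Williamson O-allylation of the phenoxide by SN2 on the allylic bromide.

Step 4
Reactants: 7 2-(allyloxy)-1,3-dimethoxybenzene
Product: 10 4-allyl-2,6-dimethoxyphenol, via 6-allyl-2,6-dimethoxycyclohexa-2,4-dienone 8 (not isolated), via 4-allyl-2,6-dimethoxycyclohexa-2,5-dienone 9 (not isolated)
Conditions: PhNEt2, 210 °C, N2
Reagents that add atoms: none
Why: para-Claisen rearrangement; the [3,3] shift to the blocked ortho carbon is followed by a Cope [3,3] shift to the para carbon and tautomerisation to the phenol.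

Step 5
Reactants: 10 4-allyl-2,6-dimethoxyphenol; 11 methyl (R)-lactate
Product: 12 methyl (S)-2-(4-allyl-2,6-dimethoxyphenoxy)propanoate
Conditions: PPh3, DIAD, THF, 0 °C to rt
Reagents that add atoms: none
Why: Mitsunobu etherification; the phenoxide displaces the activated secondary α-hydroxy ester with clean SN2 inversion, converting the (R)-lactate centre into the (S)-aryl ether centre that becomes C8.

Step 6
Reactants: 12 methyl (S)-2-(4-allyl-2,6-dimethoxyphenoxy)propanoate
Product: 14 (S)-2-(4-allyl-2,6-dimethoxyphenoxy)propanal, via aluminium hemiacetal 13 (not isolated)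
Conditions: i-Bu2AlH (1.1 equiv), CH2Cl2, −78 °C; MeOH, then aq potassium sodium tartrate (KNaC4H4O6); used crude at once
Reagents that add atoms: none
Why: DIBAL-H partial reduction; the chelated tetrahedral aluminium hemiacetal of the α-aryloxy ester survives at −78 °C and gives the aldehyde only on work-up, so C8 is untouched and over-reduction is avoided.

Step 7
Reactants: 15 catechol
Product: 16 1,2-dimethoxybenzene (veratrole)
Conditions: MeI (2.5 equiv), K2CO3, acetone, reflux
Reagents that add atoms: methyl iodide, CI
Why: Williamson ether synthesis on both phenoxides.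

Step 8
Reactants: 16 1,2-dimethoxybenzene
Product: 17 4-iodo-1,2-dimethoxybenzene
Conditions: NIS, CF3CO2H (10 mol%), MeCN, rt
Reagents that add atoms: N-iodosuccinimide, O=C1CCC(=O)N1I
Why: Electrophilic aromatic iodination goes para to a methoxy group, and the two such positions of veratrole are equivalent.

Step 9
Reactants: 14 (S)-2-(4-allyl-2,6-dimethoxyphenoxy)propanal; 17 4-iodo-1,2-dimethoxybenzene
Product: 20 (1S,2S)-2-(4-allyl-2,6-dimethoxyphenoxy)-1-(3,4-dimethoxyphenyl)propyl acetate (the target), via 1-bromoalkyl acetate 18 (not isolated), via α-acetoxyalkyl radical 19 (not isolated)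
Conditions: AcBr (1.0 equiv), ZnBr2 (1 mol%), CH2Cl2, −20 to 0 °C, then evaporate; NiBr2·MeOCH2CH2OMe (10 mol%), (4S,4'S)-4,4'-di(heptan-4-yl)-4,4',5,5'-tetrahydro-2,2'-bioxazole (12 mol%), 17 (1.2 equiv), Mn powder (3 equiv), Me3SiCl (0.3 equiv), 1,4-dioxane, rt
Reagents that add atoms: acetyl bromide, CC(Br)=O
Why: Proposed new method: acetyl bromide adds across the aldehyde C=O to give 18; a low-valent nickel–bis(oxazoline) species abstracts bromine from either C7 epimer of 18 to give the planar radical 19, which is captured by the chiral arylnickel halide formed by oxidative addition of 17, and C–C reductive elimination from the resulting trivalent nickel centre (expected to be faster than β-aryloxy elimination) forms the C7–aryl bond, the ligand-controlled facial choice, matched with the fixed 8S centre, setting 7S while Mn powder turns the catalyst over; the closest known reaction types are the nickel-catalysed enantioconvergent couplings of racemic 1-bromoalkyl esters made in situ from aldehydes and acyl bromides, and the nickel-catalysed asymmetric reductive cross-electrophile coupling of aryl iodides with secondary benzylic or α-heteroatom-substituted halides.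

**Compound list**

1 | resorcinol (benzene-1,3-diol) | Oc1cccc(O)c1 | starting material
2 | 1,3-dimethoxybenzene | COc1cccc(OC)c1 | intermediate
3 | 2,6-dimethoxyphenyllithium | [Li]c1c(OC)cccc1OC | intermediate (not isolated)
4 | dimethyl (2,6-dimethoxyphenyl)boronate | COB(OC)c1c(OC)cccc1OC | intermediate (not isolated)
5 | 2,6-dimethoxyphenol | COc1cccc(OC)c1O | intermediate
6 | allyl bromide (3-bromoprop-1-ene) | C=CCBr | starting material
7 | 2-(allyloxy)-1,3-dimethoxybenzene | C=CCOc1c(OC)cccc1OC | intermediate
8 | 6-allyl-2,6-dimethoxycyclohexa-2,4-dien-1-one (racemic) | C=CCC1(OC)C=CC=C(OC)C1=O | intermediate (not isolated)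
9 | 4-allyl-2,6-dimethoxycyclohexa-2,5-dien-1-one | C=CCC1C=C(OC)C(=O)C(OC)=C1 | intermediate (not isolated)
10 | 4-allyl-2,6-dimethoxyphenol | C=CCc1cc(OC)c(O)c(OC)c1 | intermediate
11 | methyl (R)-lactate (methyl (2R)-2-hydroxypropanoate) | C[C@@H](O)C(=O)OC | starting material
12 | methyl (S)-2-(4-allyl-2,6-dimethoxyphenoxy)propanoate | C=CCc1cc(OC)c(O[C@@H](C)C(=O)OC)c(OC)c1 | intermediate
13 | [(2S)-2-(4-allyl-2,6-dimethoxyphenoxy)-1-methoxypropoxy]diisobutylaluminium (both C1 epimers) | C=CCc1cc(OC)c(O[C@@H](C)C(OC)O[Al](CC(C)C)CC(C)C)c(OC)c1 | intermediate (not isolated)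
14 | (S)-2-(4-allyl-2,6-dimethoxyphenoxy)propanal | C=CCc1cc(OC)c(O[C@@H](C)C=O)c(OC)c1 | intermediate
15 | catechol (benzene-1,2-diol) | Oc1ccccc1O | starting material
16 | 1,2-dimethoxybenzene (veratrole) | COc1ccccc1OC | intermediate
17 | 4-iodo-1,2-dimethoxybenzene | COc1ccc(I)cc1OC | intermediate
18 | (2S)-1-bromo-2-(4-allyl-2,6-dimethoxyphenoxy)propyl acetate (both C1 epimers) | C=CCc1cc(OC)c(O[C@@H](C)C(Br)OC(C)=O)c(OC)c1 | intermediate (not isolated)
19 | (2S)-1-acetoxy-2-(4-allyl-2,6-dimethoxyphenoxy)propan-1-yl radical | C=CCc1cc(OC)c(O[C@@H](C)[CH]OC(C)=O)c(OC)c1 | intermediate (not isolated)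
20 | (1S,2S)-2-(4-allyl-2,6-dimethoxyphenoxy)-1-(3,4-dimethoxyphenyl)propyl acetate (threo; 7S,8S) | C=CCc1cc(OC)c(O[C@@H](C)[C@@H](OC(C)=O)c2ccc(OC)c(OC)c2)c(OC)c1 | target

**Step count and risks**

Total steps: 9. Longest linear sequence: 7 (steps 1, 2, 3, 4, 5, 6 and 9); steps 7 and 8 form the side branch.

Steps most likely to fail:

1. Step 9. The coupling is untested on an α-branched, β-aryloxy 1-bromoalkyl acetate. The C7 diastereoselectivity may be low, and β-aryloxy elimination to an enol acetate, allyl isomerisation or biaryl formation can compete. The fallback sets out from 14 and 17 and comes back at 20. Compound 17 is converted with i-PrMgCl·LiCl (THF, −20 °C) into (3,4-dimethoxyphenyl)magnesium chloride F1. F1 is added to 14 precomplexed with MgBr2·OEt2 in CH2Cl2 at −78 °C (Cram chelate addition) to give the threo alcohol (1S,2S)-2-(4-allyl-2,6-dimethoxyphenoxy)-1-(3,4-dimethoxyphenyl)propan-1-ol F2 together with the erythro alcohol (1R,2S)-2-(4-allyl-2,6-dimethoxyphenoxy)-1-(3,4-dimethoxyphenyl)propan-1-ol F3. After chromatographic separation F2 is acetylated (Ac2O, pyridine, DMAP) to 20. F3 is converted into 20 with inversion at C7 by a Mitsunobu reaction with AcOH (PPh3, DIAD), so both diastereomers end at 20.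

2. Step 6. The α-aryloxy aldehyde can over-reduce or lose configurational purity at C8. The fallback sets out from 12 and comes back at 14. Compound 12 is reduced fully with LiAlH4 (THF, 0 °C) to (S)-2-(4-allyl-2,6-dimethoxyphenoxy)propan-1-ol F4, a stable compound that can be stored. F4 is oxidised just before use with Dess–Martin periodinane and NaHCO3 in CH2Cl2 at 0 °C to 14.

3. Step 5. The doubly ortho-substituted phenol 10 is a hindered Mitsunobu partner and may react slowly. The fallback sets out from 10 and 11 and comes back at 12. Compound 11 is converted with Tf2O and 2,6-lutidine (CH2Cl2, −78 °C) into methyl (R)-2-(trifluoromethylsulfonyloxy)propanoate F5. F5 is displaced by the potassium phenoxide of 10 (K2CO3, MeCN, 0 °C) with SN2 inversion to give 12.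

**Further compounds**

F1 | step 9 | (3,4-dimethoxyphenyl)magnesium chloride | COc1ccc([Mg]Cl)cc1OC
F2 | step 9 | (1S,2S)-2-(4-allyl-2,6-dimethoxyphenoxy)-1-(3,4-dimethoxyphenyl)propan-1-ol | C=CCc1cc(OC)c(O[C@@H](C)[C@@H](O)c2ccc(OC)c(OC)c2)c(OC)c1
F3 | step 9 | (1R,2S)-2-(4-allyl-2,6-dimethoxyphenoxy)-1-(3,4-dimethoxyphenyl)propan-1-ol | C=CCc1cc(OC)c(O[C@@H](C)[C@H](O)c2ccc(OC)c(OC)c2)c(OC)c1
F4 | step 6 | (S)-2-(4-allyl-2,6-dimethoxyphenoxy)propan-1-ol | C=CCc1cc(OC)c(O[C@@H](C)CO)c(OC)c1
F5 | step 5 | methyl (R)-2-(trifluoromethylsulfonyloxy)propanoate | C[C@@H](OS(=O)(=O)C(F)(F)F)C(=O)OC
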